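## Retrosynthetic overview

1. The β-acetoxy ketone is the acetate of a syn-aldol, carried as a fused Δ2-isoxazoline; the oxirane comes from a tertiary-alcohol/primary-tosylate pair, and both are unmasked at the end.
2. The two different esters go onto a 5α,6α-cis-diol (a stannylene acetal tells the equatorial from the axial OH); diol and exocyclic methylene both come from a C4 ketone (Saegusa enone, OsO4, titanium methylidene).
3. The cyclopentane ring and the isoxazoline form together by intramolecular nitrile oxide cycloaddition of a (Z)-propenyl group and a CH2CH=NOH arm held trans on a cyclohexanone (cuprate addition, then enolate alkylation of a 4-substituted cyclohexenone).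
4. The cyclohexenone comes from a lipase-desymmetrised meso-cyclohex-2-ene-1,4-diol by Pd allylic alkylation; the side-chain quaternary carbinol is set by Sharpless epoxidation and hydride opening.
5. Ring order: six-membered ring (from cyclohexa-1,3-diene) → cyclopentane plus isoxazoline → oxirane last. Acyl pieces: ynoate carbocupration (Z-enoate) and Ru-catalysed asymmetric hydrogenation ((R)-2-methylbutanoate).

Conventions: ring carbons of all intermediates carry the target's hydrindane locants (C1 bears the side chain, C2 ketone, C3, C3a, C4 methylene, C5, C6, C7 bears the oxirane, C7a; C1′ is the side-chain carbinol carbon). β is the face of H-7a and α the face of H-3a. Diox = (4S)-2,2,4-trimethyl-1,3-dioxolan-4-yl; TBS = tert-butyldimethylsilyl.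

Assumption: the lipase acetylates the (S)-carbinol of the meso-diol (the sense it shows with the cyclopentene homologue); a lipase of opposite sense gives the same monoacetate by hydrolysis of the meso-diacetate.

## Route

Step 1
Reactants: 1 ethyl pent-2-ynoate
Product: 3 ethyl (Z)-3-methylpent-2-enoate, via alkenylcuprate 2 (not isolated)
Conditions: Me2CuLi (from MeLi, CuI), THF, −78 °C; MeOH, −78 °C
Reagents that add atoms: lithium dimethylcuprate, [Li+].C[Cu-]C
Why: Syn carbocupration of the ynoate puts CH3 and Cu cis at −78 °C, and protonation with retention leaves ethyl cis to the ester, i.e. the Z-enoate.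

Step 2
Reactants: 3 ethyl (Z)-3-methylpent-2-enoate
Product: 4 (Z)-3-methylpent-2-enoic acid
Conditions: LiOH, THF/MeOH/H2O, rt; then aq. HCl
Reagents that add atoms: lithium hydroxide, [Li+].[OH-]
Why: Mild ester saponification that leaves the trisubstituted alkene geometry alone.

Step 3
Reactants: 4 (Z)-3-methylpent-2-enoic acid
Product: 5 (Z)-3-methylpent-2-enoyl chloride
Conditions: (COCl)2, DMF (cat.), CH2Cl2, 0 °C
Reagents that add atoms: oxalyl chloride, ClC(=O)C(Cl)=O
Why: Acid chloride formation through the Vilsmeier-type chloroiminium salt at 0 °C, mild enough to keep the Z geometry.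

Step 4
Reactants: 6 tiglic acid
Product: 7 (R)-2-methylbutanoic acid
Conditions: H2 (1.5 atm), Ru(OAc)2[(R)-H8-BINAP] (0.5 mol %), MeOH, 15 °C
Reagents that add atoms: none
Why: Noyori-type asymmetric hydrogenation of an α,β-unsaturated acid, in which the Ru-bound carboxylate and the (R)-ligand direct H2 to the face that gives the (R) α-stereocentre.

Step 5
Reactants: 7 (R)-2-methylbutanoic acid (2 equiv; one molecule is activated, the second supplies the other acyl half)
Product: 8 (R)-2-methylbutanoic anhydride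
Conditions: DCC (0.5 equiv), CH2Cl2, 0 °C → rt; filter off the urea
Reagents that add atoms: (R)-2-methylbutanoic acid (second molecule of 7), CC[C@@H](C)C(=O)O
Why: Carbodiimide dehydration, in which the O-acylisourea of one acid molecule is acylated by the carboxylate of a second, gives the symmetric anhydride without touching the α-stereocentre.

Step 6
Reactants: 9 cyclohexa-1,3-diene
Product: 11 cis-cyclohex-2-ene-1,4-diol, via endoperoxide 10 (not isolated)
Conditions: O2, hν, tetraphenylporphyrin (cat.), CH2Cl2, −20 °C; then thiourea, MeOH, rt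
Reagents that add atoms: dioxygen, O=O
Why: [4+2] cycloaddition of singlet oxygen to the s-cis diene followed by thiourea reduction of the O–O bond keeps both C–O bonds on one face, so the diol is cis and meso.

Step 7
Reactants: 11 cis-cyclohex-2-ene-1,4-diol
Product: 12 (1S,4R)-4-hydroxycyclohex-2-en-1-yl acetate
Conditions: lipase from Pseudomonas cepacia (Amano PS), vinyl acetate, t-BuOMe, 25 °C
Reagents that add atoms: vinyl acetate, C=COC(C)=O
Why: Enzymatic desymmetrisation, in which the lipase (a serine hydrolase) acetylates only one of the two enantiotopic carbinols and so fixes the (R) carbinol (future C4) and the (S) acetate carbon (future C7).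

Step 8
Reactants: 12 (1S,4R)-4-hydroxycyclohex-2-en-1-yl acetate
Product: 13 (1S,4R)-4-(TBS-oxy)cyclohex-2-en-1-yl acetate
Conditions: TBSCl, imidazole, DMF, rt
Reagents that add atoms: tert-butyldimethylsilyl chloride, CC(C)(C)[Si](C)(C)Cl
Why: Standard silylation of the free alcohol so that only the acetate can ionise in the next step.

Step 9
Reactants: 13 (1S,4R)-4-(TBS-oxy)cyclohex-2-en-1-yl acetate; 14 triethyl phosphonoacetate
Product: 15 ethyl 2-[(1S,4R)-4-(TBS-oxy)cyclohex-2-en-1-yl]-2-(diethoxyphosphoryl)acetate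
Conditions: NaH, THF, 0 °C; Pd(PPh3)4 (5 mol %), 50 °C
Reagents that add atoms: none
Why: Tsuji–Trost allylic alkylation in which zerovalent palladium ionises the acetate with inversion and the stabilised carbanion attacks anti to the metal at the terminus remote from the silyloxy group, giving the C7–C bond with net retention.

Step 10
Reactants: 15 phosphonate
Product: 16 ethyl 2-[(1S,4R)-4-(TBS-oxy)cyclohex-2-en-1-yl]prop-2-enoate
Conditions: aq. HCHO (37 %), K2CO3, THF, 60 °C
Reagents that add atoms: formaldehyde, C=O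
Why: Horner–Wadsworth–Emmons olefination with formaldehyde turns the α-substituted phosphonoacetate into the α-substituted acrylate.

Step 11
Reactants: 16 acrylate
Product: 17 2-[(1S,4R)-4-(TBS-oxy)cyclohex-2-en-1-yl]prop-2-en-1-ol
Conditions: i-Bu2AlH, CH2Cl2, −78 °C
Reagents that add atoms: none
Why: 1,2-Reduction of the conjugated ester by the aluminium hydride gives the 2-substituted allylic alcohol.

Step 12
Reactants: 17 allylic alcohol
Product: 18 [(2S)-2-[(1S,4R)-4-(TBS-oxy)cyclohex-2-en-1-yl]oxiran-2-yl]methanol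
Conditions: Ti(OiPr)4 (10 mol %), L-(+)-diethyl tartrate (12 mol %), t-BuOOH, 4 Å sieves, CH2Cl2, −20 °C
Reagents that add atoms: tert-butyl hydroperoxide, CC(C)(C)OO
Why: Sharpless asymmetric epoxidation of a 2-substituted allylic alcohol, where L-(+)-tartrate delivers oxygen to the face that makes the oxirane carbon (S) under reagent control while the ring alkene (no free allylic OH) is inert.

Step 13
Reactants: 18 epoxy alcohol
Product: 19 (2S)-2-[(1S,4R)-4-(TBS-oxy)cyclohex-2-en-1-yl]propane-1,2-diol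
Conditions: LiAlH4, THF, 0 °C
Reagents that add atoms: none
Why: Hydride opening of the 2,2-disubstituted oxirane at its unhindered CH2 creates the methyl group and the tertiary alcohol, and the untouched C–O bond keeps the quaternary carbon (S).

Step 14
Reactants: 19 diol
Product: 20 tert-butyldimethyl{[(1R,4S)-4-Diox-cyclohex-2-en-1-yl]oxy}silane
Conditions: Me2C(OMe)2, PPTS (cat.), CH2Cl2, rt
Reagents that add atoms: 2,2-dimethoxypropane, COC(C)(C)OC
Why: Acid-catalysed transketalisation protects the 1,2-diol as its isopropylidene acetal.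

Step 15
Reactants: 20 silyl ether
Product: 21 (1R,4S)-4-Diox-cyclohex-2-en-1-ol
Conditions: Bu4NF, THF, rt
Reagents that add atoms: none
Why: Fluoride-mediated desilylation frees the allylic alcohol.

Step 16
Reactants: 21 allylic alcohol
Product: 22 (4S)-4-Diox-cyclohex-2-en-1-one
Conditions: MnO2, CH2Cl2, rt
Reagents that add atoms: none
Why: Selective allylic oxidation to the enone under neutral conditions that cannot enolise the C7 stereocentre.

Step 17
Reactants: 22 (4S)-4-Diox-cyclohex-2-en-1-one; 23 (Z)-1-bromoprop-1-ene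
Product: 26 trimethyl{[(3S,4S)-3-[(Z)-prop-1-enyl]-4-Diox-cyclohex-1-en-1-yl]oxy}silane, via (Z)-prop-1-enyllithium 24 (not isolated), via lithium di[(Z)-prop-1-enyl]cuprate 25 (not isolated)
Conditions: 23, t-BuLi (2 equiv), Et2O, −78 °C; CuI (0.5 equiv), −40 °C; then 22, Me3SiCl, THF, −78 °C
Reagents that add atoms: chlorotrimethylsilane, C[Si](C)(C)Cl
Why: Conjugate addition of a Gilman cuprate accelerated by Me3SiCl, in which the propenyl group (Z retained from the vinyllithium) adds to C7a anti to the bulky C7 substituent and the enolate is trapped regiospecifically.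

Step 18
Reactants: 26 silyl enol ether; 27 methyl bromoacetate
Product: 29 methyl 2-[(1S,2R,3S)-6-oxo-2-[(Z)-prop-1-enyl]-3-Diox-cyclohexyl]acetate, via lithium enolate 28 (not isolated)
Conditions: MeLi, THF, 0 °C; then 27, DMPU, −78 → −20 °C
Reagents that add atoms: none
Why: Regiospecific enolate generation from the silyl enol ether and enolate alkylation anti to the neighbouring propenyl group give the all-trans (all-equatorial) 2,3,4-trisubstituted cyclohexanone, setting C3a.

Step 19
Reactants: 29 keto ester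
Product: 31 (3aS,4S,5S,7aR)-4-[(Z)-prop-1-enyl]-5-Diox-hexahydro-1-benzofuran-2(3H)-one, via hydroxy ester 30 (not isolated)
Conditions: LiBH(s-Bu)3, THF, −78 °C → rt
Reagents that add atoms: none
Why: Bulky hydride reduction from the equatorial side gives the axial 4β-alkoxide, which is cis to the acetate arm and lactonises.

Step 20
Reactants: 31 lactone
Product: 32 lactol (2-hydroxy analogue of 31; anomers)
Conditions: i-Bu2AlH, CH2Cl2, −78 °C
Reagents that add atoms: none
Why: Partial reduction of the lactone stops at the stable aluminium hemiacetal at −78 °C.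

Step 21
Reactants: 32 lactol
Product: 33 2-[(1S,2S,3S,6R)-6-hydroxy-2-[(Z)-prop-1-enyl]-3-Diox-cyclohexyl]acetaldehyde oxime
Conditions: NH2OH·HCl, pyridine, EtOH, rt
Reagents that add atoms: hydroxylamine hydrochloride, Cl.NO
Why: Oxime condensation on the open hydroxy-aldehyde form of the lactol.

Step 22
Reactants: 33 hydroxy oxime
Product: 36 isoxazoline alcohol (trans-hydrindane; Δ2-isoxazoline fused on C1–C2; 1′S; H-1 α; 4β-OH; 7β-Diox), via hydroximoyl chloride 34 (not isolated), via nitrile oxide 35 (not isolated)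
Conditions: N-chlorosuccinimide, pyridine (cat.), CHCl3, rt; then Et3N (slow addition), 0.005 M, 0 °C → rt
Reagents that add atoms: none
Why: Intramolecular nitrile oxide–alkene 1,3-dipolar cycloaddition, in which the tether forces C2–C1 and O–C1′ bonding (closing the cyclopentane), syn addition to the Z-alkene fixes C1/C1′ as the syn-aldol pattern, and allylic 1,3-strain plus the trans ring fusion leave only the face that puts H-1 α.

Step 23
Reactants: 36 isoxazoline alcohol
Product: 37 tricyclic ketone (as 36 with C4=O)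
Conditions: Dess–Martin periodinane, NaHCO3, CH2Cl2, rt
Reagents that add atoms: none
Why: Dess–Martin oxidation of the secondary alcohol to the C4 ketone under non-epimerising conditions.

Step 24
Reactants: 37 tricyclic ketone
Product: 38 Δ4,5 trimethylsilyl enol ether of 37
Conditions: LiN(SiMe3)2, Me3SiCl, THF, −78 °C
Reagents that add atoms: chlorotrimethylsilane, C[Si](C)(C)Cl
Why: Kinetic deprotonation at the unhindered C5 methylene (not the C3a methine) with in situ silylation gives the Δ4,5 silyl enol ether.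

Step 25
Reactants: 38 silyl enol ether
Product: 39 enone (as 37 with C5=C6)
Conditions: Pd(OAc)2 (1.1 equiv), MeCN, rt
Reagents that add atoms: none
Why: Saegusa–Ito oxidation, where the oxa-π-allylpalladium intermediate undergoes β-hydride elimination to the C5=C6 enone.

Step 26
Reactants: 39 enone
Product: 40 5α,6α-dihydroxy ketone
Conditions: OsO4 (5 mol %), N-methylmorpholine N-oxide, citric acid, t-BuOH/H2O, rt
Reagents that add atoms: osmium tetroxide, O=[Os](=O)(=O)=O; N-methylmorpholine N-oxide, C[N+]1([O-])CCOCC1; water, O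
Why: Upjohn cis-dihydroxylation, in which OsO4 adds suprafacially from the α face, anti to the bulky β substituent on allylic C7, setting C5 and C6 together.

Step 27
Reactants: 40 diol
Product: 41 5α,6α-bis(triethylsilyl) ether
Conditions: Et3SiOTf, 2,6-lutidine, CH2Cl2, −78 → 0 °C
Reagents that add atoms: triethylsilyl trifluoromethanesulfonate, CC[Si](CC)(CC)OS(=O)(=O)C(F)(F)F
Why: Silylation of both hydroxyls with the reactive silyl triflate, with a base too weak to enolise the ketone.

Step 28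
Reactants: 41 bis-silyl ether ketone
Product: 42 4-methylene bis(triethylsilyl) ether
Conditions: Cp2Ti(μ-Cl)(μ-CH2)AlMe2 (Tebbe reagent), pyridine, THF/toluene, −40 °C → rt
Reagents that add atoms: Tebbe reagent, C[Al-]1(C)C[Ti]([Cl+]1)(C1C=CC=C1)C1C=CC=C1
Why: Tebbe methylenation (titanium methylidene, [2+2] then retro-[2+2]) converts the hindered ketone to the exocyclic methylene without base, so C3a and C5 do not epimerise and no β-elimination occurs.

Step 29
Reactants: 42 bis-silyl ether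
Product: 43 4-methylene-5α,6α-diol
Conditions: Bu4NF, THF, 0 °C
Reagents that add atoms: none
Why: Fluoride-mediated cleavage of both triethylsilyl ethers, with no base-sensitive group present.

Step 30
Reactants: 43 diol; 5 (Z)-3-methylpent-2-enoyl chloride
Product: 45 6α-[(Z)-3-methylpent-2-enoyl]oxy-5α-ol, via stannylene acetal 44 (not isolated)
Conditions: Bu2SnO, toluene, reflux (−H2O); then 5, CH2Cl2, 0 °C → rt
Reagents that add atoms: none
Why: Regioselective acylation through the dibutylstannylene acetal of a cis-diol, which activates the equatorial oxygen (C6) toward the acid chloride.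

Step 31
Reactants: 45 monoester; 8 (R)-2-methylbutanoic anhydride
Product: 46 5α-[(R)-2-methylbutanoyl]oxy-6α-[(Z)-3-methylpent-2-enoyl]oxy isoxazoline
Conditions: 8, DMAP, pyridine, 40 °C
Reagents that add atoms: none
Why: DMAP-catalysed acylation of the remaining axial allylic alcohol with the symmetric anhydride, which does not epimerise the acyl α-centre.

Step 32
Reactants: 46 diester isoxazoline
Product: 48 β-hydroxy ketone (C2=O; 1′S-OH; 7β-Diox), via β-hydroxy imine 47 (not isolated)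
Conditions: Fe powder, NH4Cl, EtOH/H2O, 80 °C
Reagents that add atoms: water, O
Why: Reductive N–O cleavage of the isoxazoline by iron and in situ imine hydrolysis unmask the syn-aldol without touching alkenes, esters or the C1 and C1′ centres.

Step 33
Reactants: 48 β-hydroxy ketone
Product: 49 triol (7β-[(2S)-1,2-dihydroxypropan-2-yl])
Conditions: AcOH/H2O (4:1), 40 °C
Reagents that add atoms: none
Why: Acid-catalysed hydrolysis of the terminal isopropylidene acetal under conditions too mild to dehydrate the aldol or ionise the allylic ester.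

Step 34
Reactants: 49 triol
Product: 50 primary p-toluenesulfonate of 49
Conditions: TsCl, pyridine, CH2Cl2, 0 °C
Reagents that add atoms: p-toluenesulfonyl chloride, Cc1ccc(cc1)S(=O)(=O)Cl
Why: Selective sulfonylation of the primary alcohol in the presence of a hindered secondary and a tertiary alcohol.

Step 35
Reactants: 50 hydroxy tosylate
Product: 51 epoxy aldol (target lacking the acetyl group)
Conditions: K2CO3, MeOH, 0 °C, 20 min
Reagents that add atoms: none
Why: Intramolecular Williamson etherification in which the tertiary alkoxide displaces the neighbouring primary tosylate, so the quaternary C–O bond and its (S) configuration are kept.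

Step 36
Reactants: 51 epoxy aldol
Product: 52 target CNP0262178.2
Conditions: Ac2O, pyridine, DMAP (cat.), CH2Cl2, 0 °C
Reagents that add atoms: acetic anhydride, CC(=O)OC(C)=O
Why: Acetylation of the secondary aldol hydroxyl under mild nucleophilic catalysis at 0 °C, which avoids β-elimination.

## Compound list

1 | ethyl pent-2-ynoate | CCC#CC(=O)OCC | starting material
2 | lithium [(E)-1-ethoxy-3-methyl-1-oxopent-2-en-2-yl](methyl)cuprate (alkenylcuprate) | CC/C(C)=C(\C(=O)OCC)[Cu-]C.[Li+] | intermediate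
3 | ethyl (Z)-3-methylpent-2-enoate | CC/C(C)=C\C(=O)OCC | intermediate
4 | (Z)-3-methylpent-2-enoic acid | CC/C(C)=C\C(=O)O | intermediate
5 | (Z)-3-methylpent-2-enoyl chloride | CC/C(C)=C\C(=O)Cl | intermediate
6 | tiglic acid, (E)-2-methylbut-2-enoic acid | C/C=C(\C)C(=O)O | starting material
7 | (R)-2-methylbutanoic acid | OC(=O)[C@H](C)CC | intermediate
8 | (R)-2-methylbutanoic anhydride | CC[C@@H](C)C(=O)OC(=O)[C@H](C)CC | intermediate
9 | cyclohexa-1,3-diene | C1=CC=CCC1 | starting material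
10 | 2,3-dioxabicyclo[2.2.2]oct-5-ene (endoperoxide) | C1CC2C=CC1OO2 | intermediate
11 | cis-cyclohex-2-ene-1,4-diol (meso) | O[C@H]1C=C[C@@H](O)CC1 | intermediate
12 | (1S,4R)-4-hydroxycyclohex-2-en-1-yl acetate | O[C@H]1C=C[C@@H](OC(C)=O)CC1 | intermediate
13 | (1S,4R)-4-(TBS-oxy)cyclohex-2-en-1-yl acetate | CC(C)(C)[Si](C)(C)O[C@H]1C=C[C@@H](OC(C)=O)CC1 | intermediate
14 | triethyl phosphonoacetate | CCOC(=O)CP(=O)(OCC)OCC | starting material
15 | ethyl 2-[(1S,4R)-4-(TBS-oxy)cyclohex-2-en-1-yl]-2-(diethoxyphosphoryl)acetate (both epimers at the acetate carbon) | CC(C)(C)[Si](C)(C)O[C@H]1C=C[C@@H](C(C(=O)OCC)P(=O)(OCC)OCC)CC1 | intermediate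
16 | ethyl 2-[(1S,4R)-4-(TBS-oxy)cyclohex-2-en-1-yl]prop-2-enoate | CC(C)(C)[Si](C)(C)O[C@H]1C=C[C@@H](C(=C)C(=O)OCC)CC1 | intermediate
17 | 2-[(1S,4R)-4-(TBS-oxy)cyclohex-2-en-1-yl]prop-2-en-1-ol | CC(C)(C)[Si](C)(C)O[C@H]1C=C[C@@H](C(=C)CO)CC1 | intermediate
18 | [(2S)-2-[(1S,4R)-4-(TBS-oxy)cyclohex-2-en-1-yl]oxiran-2-yl]methanol | CC(C)(C)[Si](C)(C)O[C@H]1C=C[C@@H]([C@@]2(CO2)CO)CC1 | intermediate
19 | (2S)-2-[(1S,4R)-4-(TBS-oxy)cyclohex-2-en-1-yl]propane-1,2-diol | CC(C)(C)[Si](C)(C)O[C@H]1C=C[C@@H]([C@@](O)(C)CO)CC1 | intermediate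
20 | tert-butyldimethyl{[(1R,4S)-4-[(4S)-2,2,4-trimethyl-1,3-dioxolan-4-yl]cyclohex-2-en-1-yl]oxy}silane | CC(C)(C)[Si](C)(C)O[C@H]1C=C[C@@H]([C@@]2(C)COC(C)(C)O2)CC1 | intermediate
21 | (1R,4S)-4-[(4S)-2,2,4-trimethyl-1,3-dioxolan-4-yl]cyclohex-2-en-1-ol | O[C@H]1C=C[C@@H]([C@@]2(C)COC(C)(C)O2)CC1 | intermediate
22 | (4S)-4-[(4S)-2,2,4-trimethyl-1,3-dioxolan-4-yl]cyclohex-2-en-1-one | O=C1C=C[C@@H]([C@@]2(C)COC(C)(C)O2)CC1 | intermediate
23 | (Z)-1-bromoprop-1-ene | C/C=C\Br | starting material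
24 | (Z)-prop-1-enyllithium | C/C=C\[Li] | intermediate
25 | lithium di[(Z)-prop-1-enyl]cuprate | C/C=C\[Cu-]/C=C\C.[Li+] | intermediate
26 | trimethyl{[(3S,4S)-3-[(Z)-prop-1-enyl]-4-Diox-cyclohex-1-en-1-yl]oxy}silane | C[Si](C)(C)OC1=C[C@H](/C=C\C)[C@@H]([C@@]2(C)COC(C)(C)O2)CC1 | intermediate
27 | methyl bromoacetate | COC(=O)CBr | starting material
28 | lithium enolate corresponding to 26 (O–Li in place of O–SiMe3) | [Li]OC1=C[C@H](/C=C\C)[C@@H]([C@@]2(C)COC(C)(C)O2)CC1 | intermediate
29 | methyl 2-[(1S,2R,3S)-6-oxo-2-[(Z)-prop-1-enyl]-3-Diox-cyclohexyl]acetate | O=C1[C@@H](CC(=O)OC)[C@H](/C=C\C)[C@@H]([C@@]2(C)COC(C)(C)O2)CC1 | intermediate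
30 | methyl 2-[(1S,2S,3S,6R)-6-hydroxy-2-[(Z)-prop-1-enyl]-3-Diox-cyclohexyl]acetate | COC(=O)C[C@H]1[C@H](/C=C\C)[C@@H]([C@@]2(C)COC(C)(C)O2)CC[C@H]1O | intermediate
31 | (3aS,4S,5S,7aR)-4-[(Z)-prop-1-enyl]-5-Diox-hexahydro-1-benzofuran-2(3H)-one | O=C1C[C@H]2[C@H](/C=C\C)[C@@H]([C@@]3(C)COC(C)(C)O3)CC[C@H]2O1 | intermediate
32 | (3aS,4S,5S,7aR)-4-[(Z)-prop-1-enyl]-5-Diox-octahydro-1-benzofuran-2-ol (anomers) | OC1C[C@H]2[C@H](/C=C\C)[C@@H]([C@@]3(C)COC(C)(C)O3)CC[C@H]2O1 | intermediate
33 | 2-[(1S,2S,3S,6R)-6-hydroxy-2-[(Z)-prop-1-enyl]-3-Diox-cyclohexyl]acetaldehyde oxime (E/Z) | ON=CC[C@H]1[C@H](/C=C\C)[C@@H]([C@@]2(C)COC(C)(C)O2)CC[C@H]1O | intermediate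
34 | hydroximoyl chloride of 33 | ON=C(Cl)C[C@H]1[C@H](/C=C\C)[C@@H]([C@@]2(C)COC(C)(C)O2)CC[C@H]1O | intermediate
35 | nitrile oxide from 34 | [O-][N+]#CC[C@H]1[C@H](/C=C\C)[C@@H]([C@@]2(C)COC(C)(C)O2)CC[C@H]1O | intermediate
36 | isoxazoline alcohol: trans-hydrindane (H-3a α; H-7a β); Δ2-isoxazoline on C1–C2 (C2=N; O on C1′; 1′-CH3; 1′S; H-1 α); 4β-OH; 7β-Diox | O[C@H]1[C@H]2CC3=NO[C@@H](C)[C@H]3[C@@H]2[C@@H]([C@@]4(C)COC(C)(C)O4)CC1 | intermediate
37 | tricyclic ketone: as 36 with C4=O | O=C1[C@H]2CC3=NO[C@@H](C)[C@H]3[C@@H]2[C@@H]([C@@]4(C)COC(C)(C)O4)CC1 | intermediate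
38 | Δ4,5 trimethylsilyl enol ether of 37 | C[Si](C)(C)OC=1[C@H]2CC3=NO[C@@H](C)[C@H]3[C@@H]2[C@@H]([C@@]4(C)COC(C)(C)O4)CC=1 | intermediate
39 | enone: as 37 with C5=C6 | O=C1[C@H]2CC3=NO[C@@H](C)[C@H]3[C@@H]2[C@@H]([C@@]4(C)COC(C)(C)O4)C=C1 | intermediate
40 | 5α,6α-dihydroxy derivative of 37 | O=C1[C@H]2CC3=NO[C@@H](C)[C@H]3[C@@H]2[C@@H]([C@@]4(C)COC(C)(C)O4)[C@H](O)[C@@H]1O | intermediate
41 | 5α,6α-bis(triethylsilyl) ether of 40 | O=C1[C@H]2CC3=NO[C@@H](C)[C@H]3[C@@H]2[C@@H]([C@@]4(C)COC(C)(C)O4)[C@H](O[Si](CC)(CC)CC)[C@@H]1O[Si](CC)(CC)CC | intermediate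
42 | 4-methylene analogue of 41 | C=C1[C@H]2CC3=NO[C@@H](C)[C@H]3[C@@H]2[C@@H]([C@@]4(C)COC(C)(C)O4)[C@H](O[Si](CC)(CC)CC)[C@@H]1O[Si](CC)(CC)CC | intermediate
43 | 4-methylene-5α,6α-diol | C=C1[C@H]2CC3=NO[C@@H](C)[C@H]3[C@@H]2[C@@H]([C@@]4(C)COC(C)(C)O4)[C@H](O)[C@@H]1O | intermediate
44 | 5,6-O-dibutylstannylene acetal of 43 | C=C1[C@H]2CC3=NO[C@@H](C)[C@H]3[C@@H]2[C@@H]([C@@]4(C)COC(C)(C)O4)[C@@H]5O[Sn](CCCC)(CCCC)O[C@H]15 | intermediate
45 | 6α-[(Z)-3-methylpent-2-enoyl]oxy-5α-ol | C=C1[C@H]2CC3=NO[C@@H](C)[C@H]3[C@@H]2[C@@H]([C@@]4(C)COC(C)(C)O4)[C@H](OC(=O)/C=C(/C)CC)[C@@H]1O | intermediate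
46 | 5α-[(R)-2-methylbutanoyl]oxy-6α-[(Z)-3-methylpent-2-enoyl]oxy isoxazoline | C=C1[C@H]2CC3=NO[C@@H](C)[C@H]3[C@@H]2[C@@H]([C@@]4(C)COC(C)(C)O4)[C@H](OC(=O)/C=C(/C)CC)[C@@H]1OC(=O)[C@H](C)CC | intermediate
47 | β-hydroxy imine (C2=NH; 1′-OH) from 46 | C=C1[C@H]2CC(=N)[C@@H]([C@H](C)O)[C@@H]2[C@@H]([C@@]3(C)COC(C)(C)O3)[C@H](OC(=O)/C=C(/C)CC)[C@@H]1OC(=O)[C@H](C)CC | intermediate
48 | β-hydroxy ketone (C2=O; 1′S-OH; 7β-Diox; both esters) | C=C1[C@H]2CC(=O)[C@@H]([C@H](C)O)[C@@H]2[C@@H]([C@@]3(C)COC(C)(C)O3)[C@H](OC(=O)/C=C(/C)CC)[C@@H]1OC(=O)[C@H](C)CC | intermediate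
49 | triol: as 48 with 7β-[(2S)-1,2-dihydroxypropan-2-yl] | C=C1[C@H]2CC(=O)[C@@H]([C@H](C)O)[C@@H]2[C@@H]([C@@](O)(C)CO)[C@H](OC(=O)/C=C(/C)CC)[C@@H]1OC(=O)[C@H](C)CC | intermediate
50 | primary p-toluenesulfonate of 49 | C=C1[C@H]2CC(=O)[C@@H]([C@H](C)O)[C@@H]2[C@@H]([C@@](O)(C)COS(=O)(=O)c3ccc(C)cc3)[C@H](OC(=O)/C=C(/C)CC)[C@@H]1OC(=O)[C@H](C)CC | intermediate
51 | epoxy aldol: target with free 1′-OH | C=C1[C@H]2CC(=O)[C@@H]([C@H](C)O)[C@@H]2[C@@H]([C@@]2(C)CO2)[C@H](OC(=O)/C=C(/C)CC)[C@@H]1OC(=O)[C@H](C)CC | intermediate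
52 | CNP0262178.2: (1R,3aS,5R,6S,7R,7aS)-1-[(1S)-1-acetoxyethyl]-4-methylene-7-[(2S)-2-methyloxiran-2-yl]-2-oxo-octahydroindene-5,6-diyl 5-[(R)-2-methylbutanoate] 6-[(Z)-3-methylpent-2-enoate] | C=C1[C@H]2CC(=O)[C@@H]([C@H](C)OC(C)=O)[C@@H]2[C@@H]([C@@]2(C)CO2)[C@H](OC(=O)/C=C(/C)CC)[C@@H]1OC(=O)[C@H](C)CC | target

## Totals and risks

Total step count: 36 (31 in the main line, 3 for acid chloride 5, 2 for anhydride 8).
Longest linear sequence: 31 steps (steps 6–36, from cyclohexa-1,3-diene).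

Three steps most likely to fail:

Step 22 (nitrile oxide cycloaddition). The risk is furoxan dimerisation or sluggish closure of the trans-fused ring. The fallback sets out from silyl enol ether 26 and comes back at tricyclic ketone 37, using a silyl nitronate dipole and no hydride detour. MeLi regenerates lithium enolate 28, which adds to nitroethylene (THF, −78 °C) to give the nitro ketone F1. Me3SiCl/Et3N (benzene, rt) turns it into the silyl nitronate F2, which cyclises onto the Z-propenyl group to the N-silyloxyisoxazolidine F3. TsOH (cat.) eliminates trimethylsilanol and gives 37.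

Step 30 (stannylene-directed acylation). The risk is wrong regiochemistry or slow acylation next to the quaternary C7 substituent. The fallback sets out from diol 43 and comes back at monoester 45, relying on kinetic orthoester opening instead of tin activation. Trimethyl orthoformate/PPTS gives the cyclic orthoformate F4. Wet AcOH opens it to the axial 5α-formate with free 6α-OH F5. Yamaguchi esterification with acid 4 (2,4,6-trichlorobenzoyl chloride, Et3N, DMAP, toluene) gives the formate enoate F6. NH3 in MeOH at 0 °C removes only the formate and gives 45.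

Step 35 (oxirane closure with the aldol and two esters present). The risk is retro-aldol, acyl migration or methanolysis. The fallback sets out from diester isoxazoline 46 and comes back at epoxy aldol 51, closing the oxirane before the aldol is unmasked. AcOH/H2O gives the isoxazoline diol F7, TsCl/pyridine the isoxazoline tosylate F8, and K2CO3/MeOH (0 °C) the epoxy isoxazoline F9. SmI2 (THF, 0 °C; then B(OH)3, aq. MeOH) cleaves the N–O bond, to which the isolated oxirane, alkenes and esters are inert, and gives 51.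

Further compounds
F1 | step 22 | nitro ketone: (2S,3R,4S)-2-(2-nitroethyl)-3-[(Z)-prop-1-enyl]-4-Diox-cyclohexan-1-one | O=C1[C@@H](CC[N+](=O)[O-])[C@H](/C=C\C)[C@@H]([C@@]2(C)COC(C)(C)O2)CC1
F2 | step 22 | silyl nitronate of F1 | O=C1[C@@H](CC=[N+]([O-])O[Si](C)(C)C)[C@H](/C=C\C)[C@@H]([C@@]2(C)COC(C)(C)O2)CC1
F3 | step 22 | N-silyloxyisoxazolidine: as 37 with C2–N single bond and N–OSiMe3 | O=C1[C@H]2CC3N(O[Si](C)(C)C)O[C@@H](C)[C@H]3[C@@H]2[C@@H]([C@@]4(C)COC(C)(C)O4)CC1
F4 | step 30 | cyclic orthoformate (5,6-O-methoxymethylidene) of 43 | C=C1[C@H]2CC3=NO[C@@H](C)[C@H]3[C@@H]2[C@@H]([C@@]4(C)COC(C)(C)O4)[C@@H]5OC(OC)O[C@H]15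
F5 | step 30 | 5α-formate with free 6α-OH | C=C1[C@H]2CC3=NO[C@@H](C)[C@H]3[C@@H]2[C@@H]([C@@]4(C)COC(C)(C)O4)[C@H](O)[C@@H]1OC=O
F6 | step 30 | 5α-formate 6α-[(Z)-3-methylpent-2-enoate] | C=C1[C@H]2CC3=NO[C@@H](C)[C@H]3[C@@H]2[C@@H]([C@@]4(C)COC(C)(C)O4)[C@H](OC(=O)/C=C(/C)CC)[C@@H]1OC=O
F7 | step 35 | isoxazoline diol: 46 with 7β-[(2S)-1,2-dihydroxypropan-2-yl] | C=C1[C@H]2CC3=NO[C@@H](C)[C@H]3[C@@H]2[C@@H]([C@@](O)(C)CO)[C@H](OC(=O)/C=C(/C)CC)[C@@H]1OC(=O)[C@H](C)CC
F8 | step 35 | isoxazoline tosylate: primary p-toluenesulfonate of F7 | C=C1[C@H]2CC3=NO[C@@H](C)[C@H]3[C@@H]2[C@@H]([C@@](O)(C)COS(=O)(=O)c4ccc(C)cc4)[C@H](OC(=O)/C=C(/C)CC)[C@@H]1OC(=O)[C@H](C)CC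
F9 | step 35 | epoxy isoxazoline: 46 with 7β-[(2S)-2-methyloxiran-2-yl] | C=C1[C@H]2CC3=NO[C@@H](C)[C@H]3[C@@H]2[C@@H]([C@@]4(C)CO4)[C@H](OC(=O)/C=C(/C)CC)[C@@H]1OC(=O)[C@H](C)CC
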